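**Retrosynthetic overview**

1. The 2-methyl-6-alkyl-1,4-benzoquinone ring is made last, by closing the bond between C-1 (the carbonyl carbon flanked by the methyl-bearing C-2 and the side-chain-bearing C-6) and C-6. The enabling feature is that the ring is a four-carbon unit C-1(=O)–C-2(CH3)=C-3H–C-4(O) plus two alkyne carbons (C-5, C-6), so a strained 4-alkynyl-4-hydroxy-2-methylcyclobutenone (25) holds C-1 as a latent ketene beside the alkyne (Moore rearrangement).
2. 25 comes from the lithium acetylide of the (E)-1,4-enyne 16 and the cyclobutenedione monoketal 22 (from diisopropyl squarate); the ketal fixes the 2,6-regiochemistry.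
3. 16 is built on lactone 8 by allylation/cross-metathesis (prenyl), propargylation, carboalumination (E-trisubstituted alkene) and alkynylation. Both side-chain ketones travel as silyl-protected carbinols and are oxidised at the end.
4. The cyclopentane with its cis vicinal quaternary methyl pair comes from meso cis-1,5-dimethylbicyclo[3.3.0]octane-3,7-dione (1): one ketone is removed, the meso mono-ketone is desymmetrised by a chiral lithium amide, and ring B is cleaved by ozonolysis.
5. Ring order: cyclopentane ring A is present in 1; ring B is sacrificed in step 4; the quinone ring is formed in step 17.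

Key step: step 17

**Remarks on the chemistry**

- 1 and diisopropyl squarate (17) are taken as catalogue compounds.
- The carbinol carbons formed in steps 5, 8 and 16 are carried as epimer mixtures (no descriptor in the SMILES), because all three are sp2 carbons in the target.
- The enantiomer of the lithium amide in step 3 is chosen so that it removes the proton leading to (1S,5R)-5. The sense is checked in a pilot run.

**Route**

Step 1
Reactants: 1 cis-1,5-dimethylbicyclo[3.3.0]octane-3,7-dione (meso)
Product: 2 mono-(2,2-dimethylpropane-1,3-diyl) ketal of 1 (meso)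
Conditions: 2,2-dimethylpropane-1,3-diol (1.0 equiv), p-TsOH (cat.), benzene, reflux, Dean–Stark; diketone and bis-ketal recycled
Reagents that add atoms: 2,2-dimethylpropane-1,3-diol, OCC(C)(C)CO
Why: Acid-catalysed ketalisation of one of two equivalent carbonyls (statistical mono-protection) leaves a single ketone for deoxygenation, and the cis ring fusion that becomes the cis-1,2-dimethyl quaternary pair is already present in 1.

Step 2
Reactants: 2 mono-ketal
Product: 4 cis-1,5-dimethylbicyclo[3.3.0]octan-3-one (meso), via hydrocarbon ketal 3 (not isolated)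
Conditions: N2H4·H2O, KOH, diethylene glycol, 130 → 200 °C; then 2 M HCl, THF, rt
Reagents that add atoms: water, O
Why: Wolff–Kishner reduction (Huang-Minlon procedure) removes the free carbonyl under base, which the ketal tolerates, and aqueous acid then unmasks the other ketone to give a meso ketone with two enantiotopic α-methylene groups.

Step 3
Reactants: 4 meso ketone
Product: 5 (1S,5R)-1,5-dimethyl-3-(trimethylsilyloxy)bicyclo[3.3.0]oct-2-ene
Conditions: the enantiomer of C2-symmetric bis(1-phenylethyl)amine that gives (1S,5R)-5, n-BuLi, LiCl, TMSCl (internal quench), THF, −100 °C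
Reagents that add atoms: chlorotrimethylsilane, C[Si](C)(C)Cl
Why: Enantioselective deprotonation of a meso ketone by a chiral lithium amide with internal silyl quench, precedented on cis-bicyclo[3.3.0]octan-3-ones, selects one of the two enantiotopic α-CH2 groups and so fixes the absolute configuration of both quaternary carbons, which are not touched again.

Step 4
Reactants: 5 silyl enol ether
Product: 6 2-[(1R,2R)-2-formyl-1,2-dimethylcyclopentyl]acetic acid (in equilibrium with its cyclic lactol form)
Conditions: O3, CH2Cl2, −78 °C; PPh3, −78 °C → rt; aqueous work-up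
Reagents that add atoms: ozone, [O-][O+]=O
Why: Ozonolysis of a silyl enol ether cleaves ring B only at the former enolate C=C bond, placing a formyl group on one quaternary carbon and a carboxymethyl group on the other, the two differently oxidised arms the target needs.

Step 5
Reactants: 6 aldehyde acid
Product: 8 (4aR,7aR)-1-allyl-4a,7a-dimethylhexahydrocyclopenta[c]pyran-3(1H)-one (epimers at C-1), via hydroxy acid 7 (not isolated)
Conditions: indium powder (In), allyl bromide, THF/H2O, rt; then 1 M HCl; p-TsOH (cat.), toluene, 60 °C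
Reagents that add atoms: allyl bromide, C=CCBr
Why: Barbier allylation with allylindium in aqueous THF attacks the aldehyde in the presence of the free acid, and the δ-hydroxy acid closes to the cis-fused δ-lactone; the new carbinol centre forms as an epimer mixture and becomes a ketone in step 19.

Step 6
Reactants: 8 allyl lactone
Product: 9 (4aR,7aR)-4a,7a-dimethyl-1-(3-methylbut-2-enyl)hexahydrocyclopenta[c]pyran-3(1H)-one
Conditions: 2-methylbut-2-ene (excess), second-generation Grubbs catalyst RuCl2(=CHPh)(PCy3)(H2IMes) (5 mol %), CH2Cl2, 40 °C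
Reagents that add atoms: 2-methylbut-2-ene, CC=C(C)C
Why: Olefin cross-metathesis of a terminal alkene with 2-methylbut-2-ene is the standard conversion of an allyl into a prenyl group and leaves the alkene in the unconjugated position required later.

Step 7
Reactants: 9 prenyl lactone
Product: 10 lactol (4aR,7aR)-4a,7a-dimethyl-1-(3-methylbut-2-enyl)octahydrocyclopenta[c]pyran-3-ol
Conditions: (i-Bu)2AlH (1.1 equiv), CH2Cl2, −78 °C; aq. potassium sodium tartrate (KNaC4H4O6)
Reagents that add atoms: none
Why: Partial reduction of a lactone to the lactol with (i-Bu)2AlH at low temperature, where the tetrahedral aluminate does not collapse, exposes the latent aldehyde of the acetic acid arm.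

Step 8
Reactants: 10 lactol
Product: 11 1-[(1R,2R)-2-(2-hydroxypent-4-yn-1-yl)-1,2-dimethylcyclopentyl]-4-methylpent-3-en-1-ol (carbinol epimers)
Conditions: Zn dust, propargyl bromide, THF / sat. aq. NH4Cl, 0 °C → rt
Reagents that add atoms: propargyl bromide, C#CCBr
Why: Zinc Barbier propargylation of the ring-opened hydroxy aldehyde form of the lactol should give the homopropargylic alcohol (propargyl, not allenyl, product with the unsubstituted reagent); the new carbinol centre is again an epimer mixture that becomes a ketone.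

Step 9
Reactants: 11 diol
Product: 12 bis(tert-butyldimethylsilyl) ether of 11
Conditions: TBSOTf (2.5 equiv), 2,6-lutidine, CH2Cl2, −78 → 0 °C
Reagents that add atoms: tert-butyldimethylsilyl trifluoromethanesulfonate, CC(C)(C)[Si](C)(C)OS(=O)(=O)C(F)(F)F
Why: Silylation with the silyl triflate protects both hindered secondary alcohols, which must be masked from AlMe3, Grignard and alkyllithium reagents and stand in for the two ketones until step 19.

Step 10
Reactants: 12 terminal alkyne
Product: 14 (2E)-5-(TBS-oxy)-6-[(1R,2R)-2-{1-(TBS-oxy)-4-methylpent-3-en-1-yl}-1,2-dimethylcyclopentyl]-3-methylhex-2-en-1-ol, via alkenylalane 13 (not isolated)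
Conditions: AlMe3 (3 equiv), Cp2ZrCl2 (0.25 equiv), CH2Cl2, 0 °C → rt; volatiles removed; n-BuLi, hexane/THF, −78 → 0 °C; (CH2O)n, rt
Reagents that add atoms: trimethylaluminium, C[Al](C)C; formaldehyde (from paraformaldehyde), C=O
Why: Negishi zirconium-catalysed carboalumination adds CH3 and Al syn across the terminal alkyne with methyl on the internal carbon, so the trisubstituted alkene forms as the E isomer, and the derived alanate is hydroxymethylated with retention while the prenyl alkene stays inert.

Step 11
Reactants: 14 allylic alcohol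
Product: 15 the corresponding (2E)-allylic bromide
Conditions: CBr4, PPh3, 2,6-lutidine (cat.), CH2Cl2, −20 → 0 °C
Reagents that add atoms: carbon tetrabromide, BrC(Br)(Br)Br
Why: Appel bromination converts the primary allylic alcohol into the bromide under near-neutral conditions without allylic transposition or loss of the silyl ethers.

Step 12
Reactants: 15 allylic bromide
Product: 16 (4E)-7-(TBS-oxy)-8-[(1R,2R)-2-{1-(TBS-oxy)-4-methylpent-3-en-1-yl}-1,2-dimethylcyclopentyl]-5-methyloct-4-en-1-yne
Conditions: HC≡CMgBr (3 equiv), CuCl (10 mol %), THF, 0 → 40 °C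
Reagents that add atoms: ethynylmagnesium bromide, C#C[Mg]Br
Why: Copper-catalysed SN2 coupling of a primary allylic bromide with an alkynyl Grignard reagent gives the skipped (1,4-) enyne with retention of the E geometry.

Step 13
Reactants: 17 diisopropyl squarate
Product: 19 3-isopropoxycyclobut-3-ene-1,2-dione, via hydroxycyclobutenone 18 (not isolated)
Conditions: LiAlH(Ot-Bu)3 (1.05 equiv), THF, −78 → −20 °C; then 6 M HCl, CH2Cl2, rt
Reagents that add atoms: water, O
Why: 1,2-Hydride addition to one squarate carbonyl followed by acid-induced allylic transposition with loss of isopropanol gives the mono-alkoxy dione that carries the ring C–H of the future quinone C-3.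

Step 14
Reactants: 19 3-isopropoxycyclobutenedione
Product: 20 1-isopropoxy-5,8-dioxaspiro[3.4]oct-1-en-3-one
Conditions: 1,2-bis(trimethylsilyloxy)ethane, TMSOTf (cat.), CH2Cl2, −78 → −20 °C
Reagents that add atoms: 1,2-bis(trimethylsilyloxy)ethane, C[Si](C)(C)OCCO[Si](C)(C)C
Why: Ketalisation with the bis-silyl ether and TMSOTf (Noyori conditions) occurs at the more electrophilic carbonyl, the one outside the vinylogous ester, which places the ketal next to the isopropoxy-bearing carbon.

Step 15
Reactants: 20 ketal vinylogous ester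
Product: 22 1-methyl-5,8-dioxaspiro[3.4]oct-1-en-3-one, via tertiary carbinol 21 (not isolated)
Conditions: MeLi, THF, −78 °C; then 1 M HCl, 0 °C
Reagents that add atoms: methyllithium, C[Li]; water, O
Why: 1,2-Addition of MeLi to the vinylogous ester carbonyl and acid-promoted transposition with loss of isopropanol (Stork–Danheiser-type enone transposition) put the methyl group next to the ketal carbon and the free carbonyl next to the ring C–H, the pattern that leads to a 2,6-disubstituted quinone.

Step 16
Reactants: 16 enyne; 22 cyclobutenedione monoketal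
Product: 25 4-hydroxy-2-methyl-4-[(4E)-7-(TBS-oxy)-8-{(1R,2R)-2-[1-(TBS-oxy)-4-methylpent-3-en-1-yl]-1,2-dimethylcyclopentyl}-5-methyloct-4-en-1-yn-1-yl]cyclobut-2-en-1-one, via lithium acetylide 23 (not isolated), via ketal carbinol 24 (not isolated)
Conditions: n-BuLi (1.0 equiv), THF, −78 °C; 22, −78 °C; aq. NH4Cl; then p-TsOH (cat.), acetone/H2O, rt
Reagents that add atoms: water, O
Why: 1,2-Addition of the lithium acetylide to the only free carbonyl gives the tertiary carbinol with fixed regiochemistry, and mild hydrolysis of the allylic ketal then releases the cyclobutenone carbonyl while the carbinol is shielded from ionisation by the adjacent ketal or carbonyl carbon; the carbinol centre is racemic and disappears in step 17.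

Step 17
Reactants: 25 4-alkynyl-4-hydroxycyclobutenone
Product: 27 2-methyl-6-[(2E)-5-(TBS-oxy)-6-{(1R,2R)-2-[1-(TBS-oxy)-4-methylpent-3-en-1-yl]-1,2-dimethylcyclopentyl}-3-methylhex-2-en-1-yl]-1,4-benzoquinone, via enynylketene 26 (not isolated)
Conditions: p-xylene (degassed, 0.01 M), 138 °C
Reagents that add atoms: none
Why: Heating opens the strained cyclobutenone by conrotatory 4π electrocyclic cleavage of the C(=O)–C(OH) bond, the hydroxyl rotating outward so that the alkynyl group lies cis to the ketene in 26. The ketene carbon (future quinone C-1) then bonds to the distal alkyne carbon (future C-6, which carries the side chain) in a 6-endo-dig closure to a phenoxyl/aryl diradical, and transfer of the hydroxyl hydrogen to the ring carbon radical should deliver the 1,4-benzoquinone directly at the correct oxidation level. The closest known reaction type is the Moore rearrangement of 4-alkynyl-4-hydroxycyclobutenones. No stereocentre is created, and the racemic carbinol centre of 25 is destroyed. Two selectivities are needed: the 2,6- rather than 2,5-pattern, which is fixed by the position of the methyl group relative to the carbinol in 25, and six- over five-membered closure, which is favoured because the alkyne substituent is a plain CH2 group that does not stabilise the vinyl radical of the 5-exo path. The silyl ethers, the prenyl alkene and the E-trisubstituted alkene are spectators under these neutral conditions.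

Step 18
Reactants: 27 bis-silyl quinone
Product: 28 2-[(2E)-5-hydroxy-6-{(1R,2R)-2-(1-hydroxy-4-methylpent-3-en-1-yl)-1,2-dimethylcyclopentyl}-3-methylhex-2-en-1-yl]-6-methyl-1,4-benzoquinone
Conditions: 48% aq. HF, MeCN, 0 °C → rt
Reagents that add atoms: none
Why: Acidic fluoride desilylation removes both silyl ethers without base, which a quinone bearing an allylic side chain would not tolerate.

Step 19
Reactants: 28 quinone diol
Product: 29 target, 2-[(2E)-6-{(1R,2R)-1,2-dimethyl-2-(4-methylpent-3-enoyl)cyclopentyl}-3-methyl-5-oxohex-2-en-1-yl]-6-methyl-1,4-benzoquinone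
Conditions: Dess–Martin periodinane (3 equiv), NaHCO3, CH2Cl2, 0 °C → rt
Reagents that add atoms: none
Why: Dess–Martin oxidation under bicarbonate buffer should convert both secondary homoallylic alcohols into the β,γ-unsaturated ketones without moving the double bonds into conjugation and leaves the quinone untouched.

**Compound list**

1 | cis-1,5-dimethylbicyclo[3.3.0]octane-3,7-dione (meso) | O=C1C[C@]2(C)CC(=O)C[C@]2(C)C1 | starting material
2 | mono-(2,2-dimethylpropane-1,3-diyl) ketal of 1 (meso) | O=C1C[C@]2(C)CC3(OCC(C)(C)CO3)C[C@]2(C)C1 | intermediate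
3 | cis-1,5-dimethylbicyclo[3.3.0]octan-3-one 2,2-dimethylpropane-1,3-diyl ketal (not isolated) | CC1(C)COC2(C[C@]3(C)CCC[C@]3(C)C2)OC1 | intermediate
4 | cis-1,5-dimethylbicyclo[3.3.0]octan-3-one (meso) | O=C1C[C@]2(C)CCC[C@]2(C)C1 | intermediate
5 | (1S,5R)-1,5-dimethyl-3-(trimethylsilyloxy)bicyclo[3.3.0]oct-2-ene | C[Si](C)(C)OC1=C[C@]2(C)CCC[C@]2(C)C1 | intermediate
6 | 2-[(1R,2R)-2-formyl-1,2-dimethylcyclopentyl]acetic acid (methyls cis) | O=C[C@]1(C)CCC[C@]1(C)CC(=O)O | intermediate
7 | 2-[(1R,2R)-2-(1-hydroxybut-3-en-1-yl)-1,2-dimethylcyclopentyl]acetic acid, carbinol epimers (not isolated) | C=CCC(O)[C@]1(C)CCC[C@]1(C)CC(=O)O | intermediate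
8 | (4aR,7aR)-1-allyl-4a,7a-dimethylhexahydrocyclopenta[c]pyran-3(1H)-one, epimers at C-1 | C=CCC2[C@]1(C)CCC[C@]1(C)CC(=O)O2 | intermediate
9 | (4aR,7aR)-4a,7a-dimethyl-1-(3-methylbut-2-enyl)hexahydrocyclopenta[c]pyran-3(1H)-one, epimers at C-1 | CC(C)=CCC2[C@]1(C)CCC[C@]1(C)CC(=O)O2 | intermediate
10 | (4aR,7aR)-4a,7a-dimethyl-1-(3-methylbut-2-enyl)octahydrocyclopenta[c]pyran-3-ol (lactol, epimers at C-1 and C-3) | CC(C)=CCC2[C@]1(C)CCC[C@]1(C)CC(O)O2 | intermediate
11 | 1-[(1R,2R)-2-(2-hydroxypent-4-yn-1-yl)-1,2-dimethylcyclopentyl]-4-methylpent-3-en-1-ol, carbinol epimers | CC(C)=CCC(O)[C@]1(C)CCC[C@]1(C)CC(O)CC#C | intermediate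
12 | bis(tert-butyldimethylsilyl) ether of 11 | CC(C)=CCC(O[Si](C)(C)C(C)(C)C)[C@]1(C)CCC[C@]1(C)CC(O[Si](C)(C)C(C)(C)C)CC#C | intermediate
13 | (E)-alkenyl(dimethyl)alane from 12: Al on the terminal alkene carbon, CH3 on the internal one (not isolated) | CC(C)=CCC(O[Si](C)(C)C(C)(C)C)[C@]1(C)CCC[C@]1(C)CC(O[Si](C)(C)C(C)(C)C)C/C(C)=C/[Al](C)C | intermediate
14 | (2E)-5-(TBS-oxy)-6-[(1R,2R)-2-{1-(TBS-oxy)-4-methylpent-3-en-1-yl}-1,2-dimethylcyclopentyl]-3-methylhex-2-en-1-ol | CC(C)=CCC(O[Si](C)(C)C(C)(C)C)[C@]1(C)CCC[C@]1(C)CC(O[Si](C)(C)C(C)(C)C)C/C(C)=C/CO | intermediate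
15 | (2E)-allylic bromide corresponding to 14 | CC(C)=CCC(O[Si](C)(C)C(C)(C)C)[C@]1(C)CCC[C@]1(C)CC(O[Si](C)(C)C(C)(C)C)C/C(C)=C/CBr | intermediate
16 | (4E)-7-(TBS-oxy)-8-[(1R,2R)-2-{1-(TBS-oxy)-4-methylpent-3-en-1-yl}-1,2-dimethylcyclopentyl]-5-methyloct-4-en-1-yne | CC(C)=CCC(O[Si](C)(C)C(C)(C)C)[C@]1(C)CCC[C@]1(C)CC(O[Si](C)(C)C(C)(C)C)C/C(C)=C/CC#C | intermediate
17 | diisopropyl squarate (3,4-diisopropoxycyclobut-3-ene-1,2-dione) | CC(C)OC1=C(OC(C)C)C(=O)C1=O | starting material
18 | 4-hydroxy-2,3-diisopropoxycyclobut-2-en-1-one (not isolated) | CC(C)OC1=C(OC(C)C)C(O)C1=O | intermediate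
19 | 3-isopropoxycyclobut-3-ene-1,2-dione | CC(C)OC1=CC(=O)C1=O | intermediate
20 | 1-isopropoxy-5,8-dioxaspiro[3.4]oct-1-en-3-one | CC(C)OC1=CC(=O)C12OCCO2 | intermediate
21 | 1-isopropoxy-3-methyl-5,8-dioxaspiro[3.4]oct-1-en-3-ol, racemic (not isolated) | CC1(O)C=C(OC(C)C)C12OCCO2 | intermediate
22 | 1-methyl-5,8-dioxaspiro[3.4]oct-1-en-3-one | CC1=CC(=O)C12OCCO2 | intermediate
23 | lithium acetylide of 16 (not isolated) | CC(C)=CCC(O[Si](C)(C)C(C)(C)C)[C@]1(C)CCC[C@]1(C)CC(O[Si](C)(C)C(C)(C)C)C/C(C)=C/CC#C[Li] | intermediate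
24 | 1-methyl-3-(alkynyl)-5,8-dioxaspiro[3.4]oct-1-en-3-ol, alkynyl = the enynyl chain of 16, carbinol epimers (not isolated) | CC(C)=CCC(O[Si](C)(C)C(C)(C)C)[C@]1(C)CCC[C@]1(C)CC(O[Si](C)(C)C(C)(C)C)C/C(C)=C/CC#CC2(O)C=C(C)C23OCCO3 | intermediate
25 | 4-hydroxy-2-methyl-4-(alkynyl)cyclobut-2-en-1-one, alkynyl = the enynyl chain of 16, carbinol epimers | CC(C)=CCC(O[Si](C)(C)C(C)(C)C)[C@]1(C)CCC[C@]1(C)CC(O[Si](C)(C)C(C)(C)C)C/C(C)=C/CC#CC2(O)C=C(C)C2=O | intermediate
26 | (Z)-enynylketene from ring opening of 25, alkynyl cis to the ketene (not isolated) | CC(C)=CCC(O[Si](C)(C)C(C)(C)C)[C@]1(C)CCC[C@]1(C)CC(O[Si](C)(C)C(C)(C)C)C/C(C)=C/CC#C/C(O)=C\C(C)=C=O | intermediate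
27 | bis-TBS ether of quinone diol 28 | CC(C)=CCC(O[Si](C)(C)C(C)(C)C)[C@]1(C)CCC[C@]1(C)CC(O[Si](C)(C)C(C)(C)C)C/C(C)=C/CC2=CC(=O)C=C(C)C2=O | intermediate
28 | 2-[(2E)-5-hydroxy-6-{(1R,2R)-2-(1-hydroxy-4-methylpent-3-en-1-yl)-1,2-dimethylcyclopentyl}-3-methylhex-2-en-1-yl]-6-methyl-1,4-benzoquinone, carbinol epimers | CC(C)=CCC(O)[C@]1(C)CCC[C@]1(C)CC(O)C/C(C)=C/CC2=CC(=O)C=C(C)C2=O | intermediate
29 | 2-[(2E)-6-{(1R,2R)-1,2-dimethyl-2-(4-methylpent-3-enoyl)cyclopentyl}-3-methyl-5-oxohex-2-en-1-yl]-6-methyl-1,4-benzoquinone (CNP0111393.1) | CC(C)=CCC(=O)[C@]1(C)CCC[C@]1(C)CC(=O)C/C(C)=C/CC2=CC(=O)C=C(C)C2=O | target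

**Step count**

Total: 19 steps. Longest linear sequence: 16 steps (steps 1–12 and 16–19); the cyclobutenone branch is 3 steps (13–15).

**Steps most likely to fail, with fallbacks**

Step 17. The ketene may close onto the proximal alkyne carbon (five-membered ring), or the diradical may abstract hydrogen from the doubly allylic CH2 and oligomerise, eroding the quinone. The fallback closes the same C-1–C-6 bond by a purely pericyclic sequence. It sets out from 25: semihydrogenation (H2, Pd on CaCO3 poisoned with Pb(OAc)2, quinoline, EtOAc) should give the (Z)-alkenyl carbinol F1. Thermolysis of F1 in toluene at 110 °C (4π ring opening, 6π electrocyclisation of the ketene onto the alkene carbon that carries the side chain, then enolisation) should give the hydroquinone F2. Oxidation of F2 with Ag2O in Et2O returns to the route at 27.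

Step 3. Discrimination between the two enantiotopic methylene groups may be insufficient. The fallback replaces the chiral base by a covalently bound auxiliary. It sets out from 4: ketalisation with anti-pentane-2,4-diol (p-TsOH, benzene, Dean–Stark) gives the C2-symmetric ketal F3, in which the two α-methylene groups are diastereotopic. Ring cleavage with Al(i-Bu)3 in CH2Cl2 at 0 °C should give the hydroxyalkyl enol ether F4 as one diastereomer (the diol enantiomer is chosen to match). Ozonolysis (O3, CH2Cl2, −78 °C; PPh3) gives the aldehyde ester F5. Indium allylation as in step 5 gives the hydroxy ester F6, and acid-catalysed lactonisation, which expels the diol, returns to the route at 8.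

Step 16. Proton transfer may compete with addition: the lithiated enyne can be deprotonated at its doubly activated CH2 and isomerise to allene or conjugated enyne, or 22 can be enolised at its methyl group. The fallback forms the alkyne–CH2 bond after the carbinol, under mild copper catalysis, and needs no lithiated enyne. It sets out from 22 and 15: lithium (trimethylsilyl)acetylide (THF, −78 °C) adds to 22 to give the silylethynyl carbinol F7, and K2CO3 in MeOH removes the silyl group to give the ethynyl carbinol F8. Coupling of F8 with allylic bromide 15 (CuI, K2CO3, n-Bu4NI, DMF, rt) returns to the route at 24, which is isolated and hydrolysed to 25 as in the second stage of step 16.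

**Further compounds**

F1 | step 17 | 4-hydroxy-2-methyl-4-[(1Z,4E)-dienyl]cyclobut-2-en-1-one, the (Z)-alkene obtained from the alkyne of 25 | CC(C)=CCC(O[Si](C)(C)C(C)(C)C)[C@]1(C)CCC[C@]1(C)CC(O[Si](C)(C)C(C)(C)C)C/C(C)=C/C/C=C\C2(O)C=C(C)C2=O
F2 | step 17 | hydroquinone of 27 (2-methyl-6-alkylbenzene-1,4-diol, bis-TBS) | CC(C)=CCC(O[Si](C)(C)C(C)(C)C)[C@]1(C)CCC[C@]1(C)CC(O[Si](C)(C)C(C)(C)C)C/C(C)=C/Cc2cc(O)cc(C)c2O
F3 | step 3 | anti-pentane-2,4-diyl ketal of 4 (the diol unit, a single enantiomer, is drawn without its configuration in F3–F6) | CC1CC(C)OC2(C[C@]3(C)CCC[C@]3(C)C2)O1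
F4 | step 3 | anti-4-{[(1S,5R)-1,5-dimethylbicyclo[3.3.0]oct-2-en-3-yl]oxy}pentan-2-ol | CC(O)CC(C)OC1=C[C@]2(C)CCC[C@]2(C)C1
F5 | step 3 | anti-4-hydroxypentan-2-yl 2-[(1R,2R)-2-formyl-1,2-dimethylcyclopentyl]acetate | O=C[C@]1(C)CCC[C@]1(C)CC(=O)OC(C)CC(C)O
F6 | step 3 | anti-4-hydroxypentan-2-yl 2-[(1R,2R)-2-(1-hydroxybut-3-en-1-yl)-1,2-dimethylcyclopentyl]acetate, carbinol epimers | C=CCC(O)[C@]1(C)CCC[C@]1(C)CC(=O)OC(C)CC(C)O
F7 | step 16 | 1-methyl-3-[(trimethylsilyl)ethynyl]-5,8-dioxaspiro[3.4]oct-1-en-3-ol (racemic) | C[Si](C)(C)C#CC1(O)C=C(C)C12OCCO2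
F8 | step 16 | 3-ethynyl-1-methyl-5,8-dioxaspiro[3.4]oct-1-en-3-ol (racemic) | C#CC1(O)C=C(C)C12OCCO2
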